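The route rests on closing ring A (the gem-dimethyl ring) between its CH2 carbon C9 and the bromine-bearing carbon C8. C8 is neopentylic, next to quaternary C7, so its bromide cannot be introduced by substitution. The key step therefore makes C8–C9 with bromine already in place: a 1-bromoalkyl radical, formed from a CHBr2 group, adds 6-endo to an acryloyl group and closes ring A in one operation. The precursor is a ring B cyclohexanone ketal whose quaternary carbon carries CH2=CH–CO and C(CH3)2–CHBr2, built by an Ireland–Claisen rearrangement. Afterwards a chiral lithium amide desymmetrizes ring B and thereby selects the spiro configuration and the enantiomer.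

Key step: step 6

Remark: the (R,R)-amide is assumed to take the axial ring B α-proton in the same spatial sense as in the known desymmetrization of 4-tert-butylcyclohexanone, which gives the S enol silane.

Step 1
Reactants: 1 1,4-dioxaspiro[4.5]decane-8-carboxylic acid; 2 1-bromo-3-methylbut-2-ene (prenyl bromide)
Product: 3 3-methylbut-2-en-1-yl 1,4-dioxaspiro[4.5]decane-8-carboxylate
Conditions: K2CO3, DMF, rt
Reagents that add atoms: none
Why: O-alkylation of the potassium carboxylate by the allylic bromide (SN2) should give the prenyl ester needed for the sigmatropic step; no stereocentre is formed.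

Step 2
Reactants: 3 3-methylbut-2-en-1-yl 1,4-dioxaspiro[4.5]decane-8-carboxylate
Product: 6 8-(2-methylbut-3-en-2-yl)-1,4-dioxaspiro[4.5]decane-8-carboxylic acid, via silyl ketene acetal 4 (not isolated), via trimethylsilyl ester 5 (not isolated)
Conditions: LiN(iPr)2, THF, −78 °C; TMSCl; −78 to 60 °C; then aqueous citric acid
Reagents that add atoms: none
Why: Ireland–Claisen rearrangement: the tetrasubstituted silyl ketene acetal 4 should rearrange through a chair [3,3] transition state, joining the ring B carbon to the prenyl C(CH3)2 carbon and so creating the two adjacent quaternary carbons (future C6 and C7), with the vinyl group as a masked aldehyde; the product keeps a mirror plane, so no stereocentre arises.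

Step 3
Reactants: 6 8-(2-methylbut-3-en-2-yl)-1,4-dioxaspiro[4.5]decane-8-carboxylic acid
Product: 8 1-[8-(2-methylbut-3-en-2-yl)-1,4-dioxaspiro[4.5]decan-8-yl]prop-2-en-1-one, via acid chloride 7 (not isolated)
Conditions: 1-chloro-N,N,2-trimethylprop-1-en-1-amine, CH2Cl2, rt; then Bu3SnCH=CH2, PdCl2(PPh3)2 (cat.), toluene, 70 °C
Reagents that add atoms: tributyl(vinyl)stannane, C=C[Sn](CCCC)(CCCC)CCCC
Why: the neutral chloro-enamine should convert the hindered acid into acid chloride 7 without harming the ketal, and Stille acylation with the vinylstannane should then give the non-enolisable vinyl ketone.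

Step 4
Reactants: 8 1-[8-(2-methylbut-3-en-2-yl)-1,4-dioxaspiro[4.5]decan-8-yl]prop-2-en-1-one
Product: 10 2-methyl-2-[8-(prop-2-enoyl)-1,4-dioxaspiro[4.5]decan-8-yl]propanal, via diol 9 (not isolated)
Conditions: OsO4 (cat.), NaIO4, 2,6-lutidine, dioxane–H2O, rt
Reagents that add atoms: sodium periodate, [Na+].[O-]I(=O)(=O)=O
Why: Lemieux–Johnson oxidation: OsO4 should dihydroxylate the electron-rich isolated vinyl group faster than the electron-poor acryloyl alkene, and periodate cleaves diol 9 to the neopentyl aldehyde, which cannot enolise.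

Step 5
Reactants: 10 2-methyl-2-[8-(prop-2-enoyl)-1,4-dioxaspiro[4.5]decan-8-yl]propanal
Product: 11 1-[8-(1,1-dibromo-2-methylpropan-2-yl)-1,4-dioxaspiro[4.5]decan-8-yl]prop-2-en-1-one
Conditions: (PhO)3P, Br2, Et3N, CH2Cl2, −78 °C to rt
Reagents that add atoms: bromine, BrBr
Why: deoxygenative gem-dibromination of an aldehyde by the triphenyl phosphite–bromine reagent (bromophosphonium activation of the carbonyl oxygen, then bromide delivery); the ketone has no α-hydrogen and should stay inert, and triethylamine shields the ketal.

Step 6
Reactants: 11 1-[8-(1,1-dibromo-2-methylpropan-2-yl)-1,4-dioxaspiro[4.5]decan-8-yl]prop-2-en-1-one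
Product: 12 rac-12-bromo-13,13-dimethyl-1,4-dioxadispiro[4.2.5.2]pentadecan-9-one
Conditions: (Me3Si)3SiH (1.1 equiv, slow addition), AIBN (cat.), benzene, 80 °C, high dilution
Reagents that add atoms: none
Why: The silyl radical abstracts one bromine of the CHBr2 group (either bromine gives the same planar 1-bromoalkyl radical), this radical adds to the terminal CH2 of the acryloyl group, and the resulting α-keto radical takes a hydrogen atom from the silane, so the C11–C12 bond (C9–C8 of the target) forms with bromine already on the neopentyl carbon. The closest known reaction type is the tin- or silicon-hydride-mediated cyclization of haloalkyl vinyl ketones, an intramolecular Giese addition. Ring A closes in the 6-endo-trig mode through a chair-like transition state, whereas the 5-exo path would need attack at the carbonyl-bearing alkene carbon and would leave an unstabilized primary radical. The only new stereocentre is the CHBr carbon; because the precursor is achiral and ring B is still mirror-symmetric it forms as the racemate, and its absolute configuration is selected in step 9. The step needs 6-endo regioselectivity, secured by the polarized, unhindered acryloyl terminus and by the two adjacent quaternary carbons that keep the chain folded, and it needs loss of only one bromine, secured by the faster abstraction from a gem-dibromide than from the secondary bromide product and by slow addition of one equivalent of silane.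

Step 7
Reactants: 12 rac-12-bromo-13,13-dimethyl-1,4-dioxadispiro[4.2.5.2]pentadecan-9-one
Product: 13 rac-12-bromo-13,13-dimethyl-9-methylidene-1,4-dioxadispiro[4.2.5.2]pentadecane
Conditions: Cp2TiMe2, toluene, 70 °C, dark
Reagents that add atoms: dimethyltitanocene Cp2TiMe2, C[Ti](C)(C1C=CC=C1)C1C=CC=C1
Why: Petasis methylenation: Cp2TiMe2 loses methane on heating to give the titanium methylidene, which should olefinate the hindered ketone through an oxatitanacyclobutane; the reagent is not basic, so the ketone is not enolised toward the γ-bromide, and ketal and alkyl bromide are left alone.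

Step 8
Reactants: 13 rac-12-bromo-13,13-dimethyl-9-methylidene-1,4-dioxadispiro[4.2.5.2]pentadecane
Product: 14 rac-8-bromo-7,7-dimethyl-11-methylidenespiro[5.5]undecan-3-one
Conditions: 1 M HCl, THF, rt
Reagents that add atoms: water, O
Why: acid-catalysed hydrolysis of the dioxolane should free the ring B ketone; at room temperature the exocyclic 1,1-disubstituted alkene should not migrate and the bromide is inert.

Step 9
Reactants: 14 rac-8-bromo-7,7-dimethyl-11-methylidenespiro[5.5]undecan-3-one
Product: 16 (6S,8R)-8-bromo-7,7-dimethyl-11-methylidenespiro[5.5]undec-1-en-3-one, via silyl enol ether 15 (not isolated)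
Conditions: (R,R)-bis(1-phenylethyl)amine, n-BuLi, LiCl, TMSCl, THF, −100 to −78 °C; then Pd(OAc)2 (cat.), O2, DMSO, rt; chromatography
Reagents that add atoms: none
Why: chiral lithium amide deprotonation with internal TMSCl quench, then Saegusa–Ito oxidation of silyl enol ether 15: ring B is locked with the tertiary-alkyl carbon C7 equatorial, and the (R,R)-amide should remove the axial α-proton on the same side of ring B in both enantiomers of 14, which fixes C6 as S; the 8R enantiomer therefore gives 16 and the 8S enantiomer gives the (6S,8S)-diastereomer, which is removed by chromatography, so this step sets C6 and selects C8, and at most half of the racemate can become 16.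

Step 10
Reactants: 16 (6S,8R)-8-bromo-7,7-dimethyl-11-methylidenespiro[5.5]undec-1-en-3-one
Product: 17 (3Z,6S,8R)-8-bromo-3-(bromomethylidene)-7,7-dimethyl-11-methylidenespiro[5.5]undec-1-ene
Conditions: [Ph3PCH2Br]Br, KOtBu, THF, −78 °C to rt; separation of the geometric isomers
Reagents that add atoms: (bromomethyl)triphenylphosphonium bromide, [Br-].BrC[P+](c1ccccc1)(c1ccccc1)c1ccccc1
Why: Wittig bromomethylenation of the only carbonyl group by Ph3P=CHBr made in the flask; the geometry is set when the oxaphosphetane forms, where bromine should turn toward the flat sp2 carbon C2 and away from the C4 methylene, so the Z isomer is expected to predominate only moderately and the E isomer has to be separated.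

Compound list
1 | 1,4-dioxaspiro[4.5]decane-8-carboxylic acid | OC(=O)C1CCC2(CC1)OCCO2 | starting material
2 | 1-bromo-3-methylbut-2-ene (prenyl bromide) | CC(C)=CCBr | starting material
3 | 3-methylbut-2-en-1-yl 1,4-dioxaspiro[4.5]decane-8-carboxylate | CC(C)=CCOC(=O)C1CCC2(CC1)OCCO2 | intermediate
4 | trimethylsilyl ketene acetal of ester 3 | CC(C)=CCOC(O[Si](C)(C)C)=C1CCC2(CC1)OCCO2 | intermediate
5 | trimethylsilyl 8-(2-methylbut-3-en-2-yl)-1,4-dioxaspiro[4.5]decane-8-carboxylate | C=CC(C)(C)C1(CCC2(CC1)OCCO2)C(=O)O[Si](C)(C)C | intermediate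
6 | 8-(2-methylbut-3-en-2-yl)-1,4-dioxaspiro[4.5]decane-8-carboxylic acid | C=CC(C)(C)C1(CCC2(CC1)OCCO2)C(O)=O | intermediate
7 | 8-(2-methylbut-3-en-2-yl)-1,4-dioxaspiro[4.5]decane-8-carbonyl chloride | C=CC(C)(C)C1(CCC2(CC1)OCCO2)C(Cl)=O | intermediate
8 | 1-[8-(2-methylbut-3-en-2-yl)-1,4-dioxaspiro[4.5]decan-8-yl]prop-2-en-1-one | C=CC(=O)C1(CCC2(CC1)OCCO2)C(C)(C)C=C | intermediate
9 | 1-[8-(3,4-dihydroxy-2-methylbutan-2-yl)-1,4-dioxaspiro[4.5]decan-8-yl]prop-2-en-1-one | C=CC(=O)C1(CCC2(CC1)OCCO2)C(C)(C)C(O)CO | intermediate
10 | 2-methyl-2-[8-(prop-2-enoyl)-1,4-dioxaspiro[4.5]decan-8-yl]propanal | C=CC(=O)C1(CCC2(CC1)OCCO2)C(C)(C)C=O | intermediate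
11 | 1-[8-(1,1-dibromo-2-methylpropan-2-yl)-1,4-dioxaspiro[4.5]decan-8-yl]prop-2-en-1-one | C=CC(=O)C1(CCC2(CC1)OCCO2)C(C)(C)C(Br)Br | intermediate
12 | rac-12-bromo-13,13-dimethyl-1,4-dioxadispiro[4.2.5.2]pentadecan-9-one (racemate) | O=C1CCC(Br)C(C)(C)C12CCC3(CC2)OCCO3 | intermediate
13 | rac-12-bromo-13,13-dimethyl-9-methylidene-1,4-dioxadispiro[4.2.5.2]pentadecane (racemate) | C=C1CCC(Br)C(C)(C)C12CCC3(CC2)OCCO3 | intermediate
14 | rac-8-bromo-7,7-dimethyl-11-methylidenespiro[5.5]undecan-3-one (racemate) | C=C1CCC(Br)C(C)(C)C12CCC(=O)CC2 | intermediate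
15 | {[(6S,8R)-8-bromo-7,7-dimethyl-11-methylidenespiro[5.5]undec-2-en-3-yl]oxy}trimethylsilane | C=C1CC[C@@H](Br)C(C)(C)[C@@]12CC=C(O[Si](C)(C)C)CC2 | intermediate
16 | (6S,8R)-8-bromo-7,7-dimethyl-11-methylidenespiro[5.5]undec-1-en-3-one | C=C1CC[C@@H](Br)C(C)(C)[C@@]12C=CC(=O)CC2 | intermediate
17 | (3Z,6S,8R)-8-bromo-3-(bromomethylidene)-7,7-dimethyl-11-methylidenespiro[5.5]undec-1-ene | C=C1CC[C@@H](Br)C(C)(C)[C@@]12C=C/C(=C\Br)CC2 | target

Total step count: 10. Longest linear sequence: 10 steps (the route is linear).

Steps most likely to fail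

Step 6 (key step). The open-chain 1-bromoalkyl radical may take a hydrogen atom before it closes the ring, or the product may lose its bromine to a further silyl radical. The fallback sets out from 11 and uses a bromine-atom-transfer radical cyclization without any hydrogen donor (CuBr, tris(2-pyridylmethyl)amine, a little AIBN as reductant, 1,2-dichloroethane, 80 °C). The α-keto radical is then capped by bromine from CuBr2, which should give rac-10,12-dibromo-13,13-dimethyl-1,4-dioxadispiro[4.2.5.2]pentadecan-9-one F1. Zn in AcOH at 0 °C should remove only the bromine next to the carbonyl group, and the route is rejoined at 12.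

Step 5. The bromophosphonium reagent or the HBr it releases may open the ketal or add bromide to the acryloyl group while the hindered aldehyde reacts slowly. The fallback sets out from 6 and installs the CHBr2 group before the enone exists:
- Silylation (iPr3SiCl, imidazole, DMF) should give the tri(propan-2-yl)silyl ester F2.
- Ozonolysis (O3, CH2Cl2, −78 °C; Me2S) through the ozonide F3 should give the aldehyde F4.
- The same (PhO)3P/Br2/Et3N treatment, now on a substrate without an enone, should give the dibromide F5.
- (COCl)2 with catalytic DMF should turn the silyl ester directly into the acid chloride F6.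
- Stille acylation as in step 3 then rejoins the route at 11.

Step 10. The ylide may add with little preference for either alkene geometry, so that much of the material ends up as the E isomer. The fallback sets out from 16 and first makes an alkene that has no geometry: Ph3P=CBr2 (from [Ph3PCHBr2]Br and KOtBu, toluene) should give (6S,8R)-8-bromo-3-(dibromomethylidene)-7,7-dimethyl-11-methylidenespiro[5.5]undec-1-ene F7. A Hirao reduction ((EtO)2P(O)H, Et3N, DMF) should then remove the more crowded bromine, the one beside the C4 methylene, and rejoin the route at 17.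

Further compounds
F1 | step 6 | rac-10,12-dibromo-13,13-dimethyl-1,4-dioxadispiro[4.2.5.2]pentadecan-9-one | O=C1C(Br)CC(Br)C(C)(C)C12CCC3(CC2)OCCO3
F2 | step 5 | tri(propan-2-yl)silyl 8-(2-methylbut-3-en-2-yl)-1,4-dioxaspiro[4.5]decane-8-carboxylate | C=CC(C)(C)C1(CCC2(CC1)OCCO2)C(=O)O[Si](C(C)C)(C(C)C)C(C)C
F3 | step 5 | tri(propan-2-yl)silyl 8-[2-(1,2,4-trioxolan-3-yl)propan-2-yl]-1,4-dioxaspiro[4.5]decane-8-carboxylate | CC(C)(C1OCOO1)C1(CCC2(CC1)OCCO2)C(=O)O[Si](C(C)C)(C(C)C)C(C)C
F4 | step 5 | tri(propan-2-yl)silyl 8-(2-methyl-1-oxopropan-2-yl)-1,4-dioxaspiro[4.5]decane-8-carboxylate | O=CC(C)(C)C1(CCC2(CC1)OCCO2)C(=O)O[Si](C(C)C)(C(C)C)C(C)C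
F5 | step 5 | tri(propan-2-yl)silyl 8-(1,1-dibromo-2-methylpropan-2-yl)-1,4-dioxaspiro[4.5]decane-8-carboxylate | BrC(Br)C(C)(C)C1(CCC2(CC1)OCCO2)C(=O)O[Si](C(C)C)(C(C)C)C(C)C
F6 | step 5 | 8-(1,1-dibromo-2-methylpropan-2-yl)-1,4-dioxaspiro[4.5]decane-8-carbonyl chloride | BrC(Br)C(C)(C)C1(CCC2(CC1)OCCO2)C(Cl)=O
F7 | step 10 | (6S,8R)-8-bromo-3-(dibromomethylidene)-7,7-dimethyl-11-methylidenespiro[5.5]undec-1-ene | C=C1CC[C@@H](Br)C(C)(C)[C@@]12C=CC(=C(Br)Br)CC2
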